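Early on, the north and north-east runs behave as we might guess: they hold the same Q and Z, the north-east run has 3.00 times the L, and at the first reading, 4.6 min, the north-east run shows more E, 0.069 M against 0.028 M.

the same everywhere: Z 0.500 M
- north: Q 0.200 M; L 0.00400 M
- south-east: Q 0.300 M; L 0.00400 M
- north-east: Q 0.200 M; L 0.0120 M
- west: Q 0.200 M; L 0.0290 M; time 60 min

- north run (time / min: [E] / M): 4.6: 0.028; 14: 0.053; 26: 0.071; 42: 0.093; 60: 0.097
- south-east run (time / min: [E] / M): 4.6: 0.039; 14: 0.094; 26: 0.123; 42: 0.141; 60: 0.143
- north-east run (time / min: [E] / M): 4.6: 0.069; 14: 0.124; 26: 0.144; 42: 0.143; 60: 0.149

(readings scatter by 0.003 M)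

- Overall: Q + Z -> E, with L as catalyst.
- Constant volume, constant temperature.
- The analysis sees a species whether free or bound.
- "The second partner" is Z.
- An order is taken over about fifteen percent of the charge, up and down.

1. the exponent of [Q] in the starting rate at the charge of the north run (at the point where two percent of the Q have become E) (one fixed amount of E, the same in the runs compared)
2. the exponent of [L] in the starting rate at the charge of the north run (at the point where two percent of the Q have become E)
3. E in the west run at 60 min, as a share of the Q charged

The ends of these two runs tell us more. Q is the limiting reagent, 0.200 M against 0.500 M of Z, yet at 60 min the north run stands at 0.097 M of E and the north-east run at 0.149 M. Each has climbed by no more than 6.00 mM since 42 min, with a scatter of 0.003 M.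

We try a picture an engineer knows: a tank with two drains in parallel. If one drain opens in proportion to L and fills E, while the other ignores L and takes Q elsewhere, then the tank empties with one time constant, and the ratio of the openings sets what reaches E.

The test is simple in logarithms. From the readings at 60 min, E over the Q that has not become E is 0.942 in the north run and 2.92 in the north-east run. Against L, on logarithmic scales, these two readings give a slope of 1.03, close to the slope of one that the picture requires.

Dividing the north ratio by its L gives 235 M⁻¹. We call this quantity, E at the end of a run per Q not become E and per unit of L charged, the split, a selectivity factor; here it is a reading from the north run. The west run has 7.25 times the L of the north run, which adds 0.860 to the base-ten logarithm of the ratio. The ratio becomes 6.83, so we commit to 87.2% of the Q as E.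

The forecast gives 88% for the west run, with orders of 0.95 in Q and 0.95 in L. Its ground for the plateaus differs from our picture: “L is therefore dying during the run”.

The flask gives 87.5% for the west run, with orders of 1.3 in Q and 1.0 in L.

    L + Z ⇌ LZ, settled at all times (49.90 M⁻¹)
    LZ + Q → E + L (33.48 M⁻¹ min⁻¹)
    Q + Z ⇌ QZ, settled at all times (8.760 M⁻¹)
    Q → Xi (0.1302 min⁻¹)

The shortfall in the west run comes from the path from Q to Xi: with that path taken away, E comes to >99.9% of the Q charged. The west result gives a split of 242 M⁻¹, and the north readings gave 235 M⁻¹. Carried to the south-east run, with 0.300 M of Q and the L of the north run, the north split gives 0.145 M of E, and the reading at 60 min is 0.143 M.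

(All runs come from a simulation on assumed constants.)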